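**Strategy.** The indane is cut at C7a–C1 and C2–C3. An exocyclic C1 alkene carried by ring-A carbon C7a (meta to both ring-A oxygens) and flanked by the C2 methine is the mark of aryl-metal addition to an allene followed by carbonyl allylation. A chiral rhodium catalyst therefore joins 2-formyl-3,5-diisopropoxyphenyl pinacol boronate (ring A) to 3,5-diisopropoxyphenylallene (ring C), forming both bonds, the cyclopentane and the C2 stereocentre in one operation. The resulting 1-methylene-indan-3-ol is completed by two arylations: guaiacol replaces the ionisable C3 hydroxyl trans to the C2 aryl group, and a Heck reaction converts C1=CH2 into the E-benzylidene before selective de-isopropylation.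

Key step: step 5

Assumption 1: indane numbering is used for every bicyclic compound (C1 = alkylidene or carbonyl carbon, C2 = carbon bearing the 3,5-dioxygenated aryl group, C3 = carbon bearing hydroxyl or guaiacyl, ring-A oxygens at C4 and C6); in this numbering the target is (1E,2S,3S).
Assumption 2: the closed transition state of step 5 should place the new hydroxyl cis to the C2 aryl group, so 9 is drawn as the cis alcohol; C3 is ionised in step 6, so the trans epimer would serve equally.
Assumption 3: the sense of induction of the chiral ligand cannot be predicted; the antipode that delivers 2S is to be used.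

Step 1
Reactants: 1 5-bromoresorcinol
Product: 2 1-bromo-3,5-diisopropoxybenzene
Conditions: 2-bromopropane (3 equiv), K2CO3 (3 equiv), DMF, 70 °C
Reagents that add atoms: 2-bromopropane, CC(C)Br
Why: Williamson ether synthesis; both phenoxide oxygens are alkylated and the aryl bromide is inert to carbonate.

Step 2
Reactants: 2 1-bromo-3,5-diisopropoxybenzene
Product: 4 2-bromo-4,6-diisopropoxybenzaldehyde, via aryl iminium chloride 3 (not isolated)
Conditions: POCl3 (2 equiv), DMF, 0 → 80 °C; then ice–water, rt
Reagents that add atoms: N,N-dimethylformamide, CN(C)C=O; water, O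
Why: Vilsmeier–Haack formylation; the chloroiminium ion should attack the position ortho to bromine (para to one ether, ortho to the other) in preference to the more hindered site between the two isopropoxy groups, and water hydrolyses the iminium salt.

Step 3
Reactants: 4 2-bromo-4,6-diisopropoxybenzaldehyde
Product: 5 2-formyl-3,5-diisopropoxyphenylboronic acid pinacol ester
Conditions: B2pin2 (1.2 equiv), PdCl2(dppf) (3 mol %), KOAc (3 equiv), dioxane, 90 °C
Reagents that add atoms: bis(pinacolato)diboron, CC1(C)OB(OC1(C)C)B1OC(C)(C)C(C)(C)O1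
Why: Miyaura borylation; the weak acetate base leaves the aldehyde untouched and suppresses Suzuki homocoupling, so boron ends at the ring position meta to both ethers.

Step 4
Reactants: 2 1-bromo-3,5-diisopropoxybenzene; 6 propargyl bromide
Product: 8 1-(propa-1,2-dienyl)-3,5-diisopropoxybenzene, via 3,5-diisopropoxyphenylmagnesium bromide 7 (not isolated)
Conditions: Mg, THF, reflux; then CuBr (5 mol %), 6 (1.2 equiv), THF, −20 °C → rt
Reagents that add atoms: none
Why: Grignard formation followed by copper-catalysed SN2′ substitution of propargyl bromide, in which the aryl group is delivered to the alkyne terminus and the terminal arylallene results.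

Step 5
Reactants: 5 2-formyl-3,5-diisopropoxyphenylboronic acid pinacol ester; 8 1-(propa-1,2-dienyl)-3,5-diisopropoxybenzene
Product: 9 (2S,3S)-2-(3,5-diisopropoxyphenyl)-4,6-diisopropoxy-1-methyleneindan-3-ol (2,3-cis)
Conditions: [RhCl(C2H4)2]2 (2.5 mol %), (R)- or (S)-DTBM-SEGPHOS (6 mol %, antipode that gives 2S), KOH (0.3 equiv), degassed dioxane/H2O (10:1), 50 °C, 8 (1.5 equiv) added slowly
Reagents that add atoms: none
Why: Proposed new method: transmetalation of 5 to the chiral hydroxo-rhodium(I) complex gives an aryl-rhodium at C7a, which adds across the terminal C=C of 8 on the face away from its aryl group, so that C7a bonds to the central allene carbon (C7a–C1) and rhodium rests on the primary terminus of the resulting allyl complex. That allylrhodium attacks the ortho aldehyde through its aryl-bearing γ-carbon in a closed, oxygen-bound six-membered transition state (C2–C3), a 5-exo-trig closure of the cyclopentane that leaves C1=CH2 exocyclic, and water releases the alcohol and regenerates Rh–OH. The closest known reaction types are the palladium(II)- and rhodium(I)-catalysed [3+2] annulations of 2-formylaryl boron reagents with allenes to cis-2-substituted 3-alkylidene-indan-1-ols and the rhodium(I)/bisphosphine-catalysed enantioselective [3+2] annulation of aryl ketimines with allenes; the enantioselective aldehyde/arylallene pairing is the untested element. C2 is set by the ligand, which decides the face of the allyl terminus that meets the carbonyl group, and C3 follows from the bicyclic transition state, in which the aryl group (cis to CH2–Rh) and the carbonyl oxygen lie on the same side of the forming ring, hence the cis alcohol. The step needs aryl delivery to the central allene carbon and γ-selective allylation, and both are secured by the preference of rhodium for the unhindered CH2 terminus and by the ortho formyl group, which makes carbonyl capture intramolecular and faster than protonation of the allylrhodium.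

Step 6
Reactants: 9 (2S,3S)-2-(3,5-diisopropoxyphenyl)-4,6-diisopropoxy-1-methyleneindan-3-ol; 10 guaiacol
Product: 11 (2S,3S)-2-(3,5-diisopropoxyphenyl)-3-(4-hydroxy-3-methoxyphenyl)-4,6-diisopropoxy-1-methyleneindane (2,3-trans)
Conditions: guaiacol (5 equiv), TsOH·H2O (5 mol %), CH2Cl2, −20 → 0 °C
Reagents that add atoms: none
Why: Friedel–Crafts alkylation; the 2,4-dialkoxybenzylic alcohol ionises under mild acid that should leave the methylene group alone, and guaiacol captures the planar C3 cation para to its hydroxyl (the stronger donor) on the face opposite the C2 aryl group, which sets C3 as the trans (3S) centre whatever the C3 configuration of 9.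

Step 7
Reactants: 11 (2S,3S)-2-(3,5-diisopropoxyphenyl)-3-(4-hydroxy-3-methoxyphenyl)-4,6-diisopropoxy-1-methyleneindane
Product: 12 (2S,3S)-2-(3,5-diisopropoxyphenyl)-3-(4-isopropoxy-3-methoxyphenyl)-4,6-diisopropoxy-1-methyleneindane
Conditions: 2-bromopropane (3 equiv), K2CO3 (2 equiv), DMF, 60 °C
Reagents that add atoms: 2-bromopropane, CC(C)Br
Why: Williamson ether synthesis; carbonate deprotonates only the phenol, so the benzylic and allylic C–H bonds at C2 and C3 and the alkene are not touched.

Step 8
Reactants: 13 4-bromo-2-methoxyphenol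
Product: 14 4-bromo-1-isopropoxy-2-methoxybenzene
Conditions: 2-bromopropane (2 equiv), K2CO3 (2 equiv), DMF, 60 °C
Reagents that add atoms: 2-bromopropane, CC(C)Br
Why: Williamson ether synthesis on a simple phenol gives the Heck partner with the same protecting group as the rest of the molecule.

Step 9
Reactants: 12 (2S,3S)-2-(3,5-diisopropoxyphenyl)-3-(4-isopropoxy-3-methoxyphenyl)-4,6-diisopropoxy-1-methyleneindane; 14 4-bromo-1-isopropoxy-2-methoxybenzene
Product: 15 (1E,2S,3S)-1-(4-isopropoxy-3-methoxybenzylidene)-2-(3,5-diisopropoxyphenyl)-3-(4-isopropoxy-3-methoxyphenyl)-4,6-diisopropoxyindane (hexa-O-isopropylgnetulin)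
Conditions: Pd2(dba)3 (2.5 mol %), [(t-Bu)3PH]BF4 (10 mol %), Cy2NMe (1.5 equiv), 14 (1.3 equiv), dioxane, 90 °C
Reagents that add atoms: none
Why: Mizoroki–Heck arylation of a 1,1-disubstituted styrene; syn-carbopalladation puts the aryl group on the CH2 terminus and palladium on C1, β-hydride elimination from the new benzylic CH2 gives the conjugated trisubstituted alkene, the E isomer should prevail because the aryl group avoids the peri C7–H, and the bulky phosphine with the amine base should return Pd–H to Pd(0) quickly enough to limit double-bond migration.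

Step 10
Reactants: 15 hexa-O-isopropylgnetulin
Product: 16 gnetulin, (1E,2S,3S)-1-(4-hydroxy-3-methoxybenzylidene)-2-(3,5-dihydroxyphenyl)-3-(4-hydroxy-3-methoxyphenyl)indane-4,6-diol
Conditions: BCl3 (1 M in CH2Cl2, 12 equiv), CH2Cl2, −78 → 0 °C; then MeOH, H2O
Reagents that add atoms: none
Why: Lewis-acid ether cleavage; BCl3 removes secondary isopropyl aryl ethers at low temperature by SN1-like C–O scission while aryl methyl ethers persist, and the cold, short exposure should spare the acid-sensitive exocyclic stilbene and both stereocentres.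

**Compound list**

1 | 5-bromoresorcinol | Oc1cc(O)cc(Br)c1 | starting material
2 | 1-bromo-3,5-diisopropoxybenzene | CC(C)Oc1cc(Br)cc(OC(C)C)c1 | intermediate
3 | (2-bromo-4,6-diisopropoxybenzylidene)dimethyliminium chloride | C[N+](C)=Cc1c(Br)cc(OC(C)C)cc1OC(C)C.[Cl-] | intermediate (not isolated)
4 | 2-bromo-4,6-diisopropoxybenzaldehyde | O=Cc1c(Br)cc(OC(C)C)cc1OC(C)C | intermediate
5 | 2-formyl-3,5-diisopropoxyphenylboronic acid pinacol ester | O=Cc1c(OC(C)C)cc(OC(C)C)cc1B1OC(C)(C)C(C)(C)O1 | intermediate
6 | propargyl bromide | C#CCBr | starting material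
7 | 3,5-diisopropoxyphenylmagnesium bromide | CC(C)Oc1cc([Mg]Br)cc(OC(C)C)c1 | intermediate (not isolated)
8 | 1-(propa-1,2-dienyl)-3,5-diisopropoxybenzene | C=C=Cc1cc(OC(C)C)cc(OC(C)C)c1 | intermediate
9 | (2S,3S)-2-(3,5-diisopropoxyphenyl)-4,6-diisopropoxy-1-methyleneindan-3-ol (2,3-cis) | C=C2c3cc(OC(C)C)cc(OC(C)C)c3[C@@H](O)[C@H]2c2cc(OC(C)C)cc(OC(C)C)c2 | intermediate
10 | guaiacol | COc1ccccc1O | starting material
11 | (2S,3S)-2-(3,5-diisopropoxyphenyl)-3-(4-hydroxy-3-methoxyphenyl)-4,6-diisopropoxy-1-methyleneindane (2,3-trans) | C=C2c3cc(OC(C)C)cc(OC(C)C)c3[C@H](c3ccc(O)c(OC)c3)[C@H]2c2cc(OC(C)C)cc(OC(C)C)c2 | intermediate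
12 | (2S,3S)-2-(3,5-diisopropoxyphenyl)-3-(4-isopropoxy-3-methoxyphenyl)-4,6-diisopropoxy-1-methyleneindane | C=C2c3cc(OC(C)C)cc(OC(C)C)c3[C@H](c3ccc(OC(C)C)c(OC)c3)[C@H]2c2cc(OC(C)C)cc(OC(C)C)c2 | intermediate
13 | 4-bromo-2-methoxyphenol | COc1cc(Br)ccc1O | starting material
14 | 4-bromo-1-isopropoxy-2-methoxybenzene | COc1cc(Br)ccc1OC(C)C | intermediate
15 | (1E,2S,3S)-1-(4-isopropoxy-3-methoxybenzylidene)-2-(3,5-diisopropoxyphenyl)-3-(4-isopropoxy-3-methoxyphenyl)-4,6-diisopropoxyindane | COc1cc(/C=C2/c3cc(OC(C)C)cc(OC(C)C)c3[C@H](c3ccc(OC(C)C)c(OC)c3)[C@H]2c2cc(OC(C)C)cc(OC(C)C)c2)ccc1OC(C)C | intermediate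
16 | gnetulin | COc1cc(/C=C2/c3cc(O)cc(O)c3[C@H](c3ccc(O)c(OC)c3)[C@H]2c2cc(O)cc(O)c2)ccc1O | target

**Step count and risks**

Total steps: 10. Longest linear sequence: 8 steps (1, 2, 3, 5, 6, 7, 9, 10).

Step 5 (new method). The process at risk is facial discrimination in the allylation: the ligand may not distinguish the two faces of the allyl terminus well enough, so that C2 forms with low enantiomeric purity. The fallback uses known chemistry, replaces asymmetric catalysis by resolution, sets out from 5 and 8 and returns to the route at 11. The annulation is run with an achiral catalyst of the established kind ([Rh(OH)(cod)]2, aqueous KOH, dioxane) to give the racemic cis-alcohol F1. The conditions of step 6 convert it into the racemic trans-phenol F2. Acylation of the phenol with (1S)-camphanic chloride (Et3N, DMAP, CH2Cl2) gives two diastereomeric aryl esters, the (2S,3S)-camphanate F3 and the (2R,3R)-camphanate F4, which are separated by chromatography or crystallisation. Methanolysis of F3 (K2CO3, MeOH, 0 °C) gives 11.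

Step 9. The process at risk is the direction of β-hydride elimination: the tertiary alkylpalladium at C1 can lose the ring hydrogen at C2 instead of a hydrogen of the new benzylic CH2, which moves the double bond into the ring and erases the C2 stereocentre; palladium hydride can isomerise the product in the same sense. The fallback sets out from 12, returns at 15, and builds the alkene by carbonyl addition and syn-elimination.
- Oxidative cleavage of the methylene group (cat. OsO4, NaIO4, 2,6-lutidine, dioxane/H2O) gives the trans-indan-1-one F5; the trans arrangement is the thermodynamically preferred one should C2 enolise.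
- Commercial vanillyl alcohol is O-isopropylated (2-bromopropane, K2CO3, DMF) to 4-isopropoxy-3-methoxybenzyl alcohol F6, converted with concentrated HCl into 4-isopropoxy-3-methoxybenzyl chloride F7, and then with magnesium (THF, 0 °C, high dilution) into the benzylmagnesium chloride F8.
- The organocerium reagent made from F8 and anhydrous CeCl3 adds to the enolisable ketone F5 at −78 °C on the face opposite the C2 aryl group to give the tertiary alcohol F9, whose hydroxyl is then anti to the C2 hydrogen.
- Thermal syn-elimination with the inner salt methyl N-(triethylammoniumsulfonyl)carbamate (toluene, 50 °C) can therefore only take a benzylic hydrogen of the side chain and should give 15.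

Step 6. The process at risk is site selectivity on guaiacol: the cation can also attack para to the methoxy group and give a regioisomeric aryl group that is hard to separate. The fallback sets out from 9, returns at 12, and blocks that position. Alcohol 9 is treated under the conditions of step 6 with commercial 5-bromo-2-methoxyphenol, in which only the position para to the hydroxyl remains strongly activated, to give the trans-bromophenol F10. O-Isopropylation as in step 7 gives the aryl bromide F11. Bromine–lithium exchange (n-BuLi, THF, −78 °C) with immediate protonation by methanol removes the blocking bromine and gives 12.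

**Further compounds**

F1 | step 5 | racemic cis-2-(3,5-diisopropoxyphenyl)-4,6-diisopropoxy-1-methyleneindan-3-ol (both enantiomers written) | C=C2c3cc(OC(C)C)cc(OC(C)C)c3[C@@H](O)[C@H]2c2cc(OC(C)C)cc(OC(C)C)c2.C=C2c3cc(OC(C)C)cc(OC(C)C)c3[C@H](O)[C@@H]2c2cc(OC(C)C)cc(OC(C)C)c2
F2 | step 5 | racemic trans-2-(3,5-diisopropoxyphenyl)-3-(4-hydroxy-3-methoxyphenyl)-4,6-diisopropoxy-1-methyleneindane (both enantiomers written) | C=C2c3cc(OC(C)C)cc(OC(C)C)c3[C@H](c3ccc(O)c(OC)c3)[C@H]2c2cc(OC(C)C)cc(OC(C)C)c2.C=C2c3cc(OC(C)C)cc(OC(C)C)c3[C@@H](c3ccc(O)c(OC)c3)[C@@H]2c2cc(OC(C)C)cc(OC(C)C)c2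
F3 | step 5 | (1S,4R)-camphanate ester of the phenol of (2S,3S)-11 | C=C2c3cc(OC(C)C)cc(OC(C)C)c3[C@H](c3ccc(OC(=O)[C@@]45CC[C@@](C)(C(=O)O4)C5(C)C)c(OC)c3)[C@H]2c2cc(OC(C)C)cc(OC(C)C)c2
F4 | step 5 | (1S,4R)-camphanate ester of the phenol of the (2R,3R) enantiomer of 11 | C=C2c3cc(OC(C)C)cc(OC(C)C)c3[C@@H](c3ccc(OC(=O)[C@@]45CC[C@@](C)(C(=O)O4)C5(C)C)c(OC)c3)[C@@H]2c2cc(OC(C)C)cc(OC(C)C)c2
F5 | step 9 | (2S,3S)-2-(3,5-diisopropoxyphenyl)-3-(4-isopropoxy-3-methoxyphenyl)-4,6-diisopropoxyindan-1-one | O=C2c3cc(OC(C)C)cc(OC(C)C)c3[C@H](c3ccc(OC(C)C)c(OC)c3)[C@H]2c2cc(OC(C)C)cc(OC(C)C)c2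
F6 | step 9 | 4-isopropoxy-3-methoxybenzyl alcohol | COc1cc(CO)ccc1OC(C)C
F7 | step 9 | 4-isopropoxy-3-methoxybenzyl chloride | COc1cc(CCl)ccc1OC(C)C
F8 | step 9 | (4-isopropoxy-3-methoxybenzyl)magnesium chloride | COc1cc(C[Mg]Cl)ccc1OC(C)C
F9 | step 9 | (1R,2S,3S)-1-(4-isopropoxy-3-methoxybenzyl)-2-(3,5-diisopropoxyphenyl)-3-(4-isopropoxy-3-methoxyphenyl)-4,6-diisopropoxyindan-1-ol | O[C@@]2(Cc4ccc(OC(C)C)c(OC)c4)c3cc(OC(C)C)cc(OC(C)C)c3[C@H](c3ccc(OC(C)C)c(OC)c3)[C@H]2c2cc(OC(C)C)cc(OC(C)C)c2
F10 | step 6 | (2S,3R)-3-(2-bromo-4-hydroxy-5-methoxyphenyl)-2-(3,5-diisopropoxyphenyl)-4,6-diisopropoxy-1-methyleneindane (2,3-trans, same spatial arrangement as 11) | C=C2c3cc(OC(C)C)cc(OC(C)C)c3[C@H](c3cc(OC)c(O)cc3Br)[C@H]2c2cc(OC(C)C)cc(OC(C)C)c2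
F11 | step 6 | (2S,3R)-3-(2-bromo-4-isopropoxy-5-methoxyphenyl)-2-(3,5-diisopropoxyphenyl)-4,6-diisopropoxy-1-methyleneindane | C=C2c3cc(OC(C)C)cc(OC(C)C)c3[C@H](c3cc(OC)c(OC(C)C)cc3Br)[C@H]2c2cc(OC(C)C)cc(OC(C)C)c2
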